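**Retrosynthetic overview**

- The target is 3',7-dihydroxy-4',5-dimethoxy-5'-prenylisoflavone. The last four steps only sort out oxygen substituents (3'-O-silyl, 4'-O-methyl, release of 3'-OH and 7-OH), so the whole skeleton is already present in catechol isoflavone 14.
- Key disconnection of 14: C3–C1' and O1–C2. Ring C is the only ring built and is closed last, between ring A enaminone 5 (which supplies C2, C3, C4) and 3-prenylcatechol 11 (ring B), the latter oxidized at an anode to its ortho-quinone.
- Feature on which this rests: in ring B, C1' is para to O4' and meta to O3', and the prenyl group sits on C5' next to O4'. This is the pattern left when a carbon nucleophile adds to C5 of 3-prenyl-1,2-benzoquinone, the open position β to the C1 carbonyl and remote from the side chain. Neither catechol oxygen ends up ortho to the new bond, so only the ring A phenol can close a ring.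
- Enaminone 5 comes in three steps from 2',4',6'-trihydroxyacetophenone; catechol 11 comes in three steps from catechol by directed ortho-lithiation and prenylation.

Key step: step 7

Remark: the target has no stereocenter; the only stereochemical element on the way is the E double bond of enaminone 5. Isoflavone positions are numbered in the usual way (ring A C5–C8, ring C O1–C4, ring B primed), and "prenyl" means 3-methylbut-2-en-1-yl.

**Route**

Step 1
Reactants: 1 2',4',6'-trihydroxyacetophenone
Product: 2 2',6'-dihydroxy-4'-(methoxymethoxy)acetophenone
Conditions: MOMCl (1.0 equiv), DIPEA (1.1 equiv), THF, 0 °C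
Reagents that add atoms: chloromethyl methyl ether (MOMCl), COCCl
Why: Williamson-type O-alkylation in which the 4'-hydroxyl, para to the ketone, is the most acidic and least hindered of the three, so one equivalent of the chloride should etherify it before the two ortho hydroxyls, which are deactivated by hydrogen bonding to the carbonyl and by the flanking acetyl group.

Step 2
Reactants: 2 2',6'-dihydroxy-4'-(methoxymethoxy)acetophenone
Product: 3 2'-hydroxy-6'-methoxy-4'-(methoxymethoxy)acetophenone
Conditions: MeI (1.1 equiv), K2CO3 (1.2 equiv), acetone, rt
Reagents that add atoms: iodomethane, CI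
Why: Williamson O-methylation in which the ortho hydroxyl that is free of the carbonyl chelate reacts, after which the remaining hydroxyl is locked in a strong intramolecular hydrogen bond and should resist a second methylation at room temperature, as in the classical mono-methylation of 2',6'-dihydroxyacetophenones.

Step 3
Reactants: 3 2'-hydroxy-6'-methoxy-4'-(methoxymethoxy)acetophenone; 4 N,N-dimethylformamide dimethyl acetal
Product: 5 (E)-3-(dimethylamino)-1-[2-hydroxy-6-methoxy-4-(methoxymethoxy)phenyl]prop-2-en-1-one
Conditions: 4 (1.5 equiv), toluene, 90 °C
Reagents that add atoms: none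
Why: Condensation of the acidic acetyl methyl group with the amide acetal (enaminone formation) with loss of two methanol should give the conjugated, thermodynamically favoured E vinylogous amide, and the chelated phenol is left untouched, as is usual for 2'-hydroxyacetophenones.

Step 4
Reactants: 6 catechol
Product: 7 1,2-bis(methoxymethoxy)benzene
Conditions: MOMCl (2.4 equiv), DIPEA (3 equiv), CH2Cl2, 0 °C to rt
Reagents that add atoms: chloromethyl methyl ether (MOMCl), COCCl
Why: Williamson-type double O-alkylation of both phenols gives the bis(methoxymethyl) ether, whose acetal oxygens direct the metalation of the next step.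

Step 5
Reactants: 7 1,2-bis(methoxymethoxy)benzene; 8 prenyl bromide (1-bromo-3-methylbut-2-ene)
Product: 10 1,2-bis(methoxymethoxy)-3-(3-methylbut-2-en-1-yl)benzene, via 2,3-bis(methoxymethoxy)phenyllithium 9 (not isolated)
Conditions: n-BuLi, TMEDA, THF, 0 °C; then 8, −78 °C to rt
Reagents that add atoms: none
Why: Directed ortho-metalation in which the MOM ether directs n-BuLi to the adjacent ring carbon (both ortho positions are equivalent), and the aryllithium displaces bromide at the primary CH2 terminus of prenyl bromide (SN2), the fully substituted γ-carbon being too hindered for SN2' attack.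

Step 6
Reactants: 10 1,2-bis(methoxymethoxy)-3-(3-methylbut-2-en-1-yl)benzene
Product: 11 3-prenylcatechol, 3-(3-methylbut-2-en-1-yl)benzene-1,2-diol
Conditions: conc. HCl (cat.), MeOH, rt
Reagents that add atoms: none
Why: Acid-catalysed transacetalization with methanol removes both MOM groups as dimethoxymethane, and with dilute acid at room temperature the trisubstituted olefin should not be protonated fast enough to cyclize onto the new ortho hydroxyl.

Step 7
Reactants: 5 (E)-3-(dimethylamino)-1-[2-hydroxy-6-methoxy-4-(methoxymethoxy)phenyl]prop-2-en-1-one; 11 3-prenylcatechol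
Product: 14 3',4'-dihydroxy-5-methoxy-7-(methoxymethoxy)-5'-prenylisoflavone, via 3-prenyl-ortho-benzoquinone 12 (not isolated), via 2-(dimethylamino)isoflavanone aminal 13 (not isolated)
Conditions: graphite anode, Pt cathode, undivided cell, constant potential at the foot of the catechol wave (about +0.4 V vs Ag/AgCl, to be set by cyclic voltammetry), 5 (1.3 equiv), NaH2PO4/Na2HPO4 buffer (pH 7)–MeCN 1:1, rt, about 2 F/mol; then AcOH, 40 °C
Reagents that add atoms: none
Why: Proposed new method: catechol 11 is the most easily oxidized species in the cell and should lose two electrons and two protons at the carbon anode to give quinone 12, whose C5 (β to the C1 carbonyl, para to the C2 oxygen and farthest from the prenyl group) accepts the nucleophilic α-carbon of vinylogous amide 5 in a Michael addition, after which enolization restores the aromatic catechol and leaves an α-aryl iminium ion carrying the new C3–C1' bond. The closest known reaction types are the anodic oxidation of catechols with in situ Michael addition of 1,3-dicarbonyl carbon nucleophiles, the Nenitzescu addition of enaminones to quinones, and the electrophile-triggered domino cyclization of ortho-hydroxyaryl enaminones to 3-substituted chromones, the new element being an electrogenerated ortho-quinone as the electrophile in the last of these. Ring C should close when the ring A phenol attacks the iminium carbon (6-exo-trig onto the C=N+ bond) to give aminal 13, and loss of dimethylamine across C2–C3, completed by the warming in acetic acid, gives the chromone with its O1–C2 bond. No stereocenter survives, since C2 and C3 of 13 both become trigonal. The step needs attack at C5 and not at C4, no Nenitzescu-type furan closure and no isomerization of 12 to a quinone methide: the prenyl group shields C4, the catechol oxygens of the adduct lie meta and para to the new bond so that only the ring A phenol can reach the iminium carbon, and an excess of 5 at pH 7 should trap 12 quickly while the liberated dimethylamine stays protonated and cannot add to the quinone. The product catechol carries an electron-poor chromone and should be harder to oxidize than the alkyl-substituted 11, so electrolysis at the foot of the first wave with about two faradays per mole is expected to stop at 14.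

Step 8
Reactants: 14 3',4'-dihydroxy-5-methoxy-7-(methoxymethoxy)-5'-prenylisoflavone
Product: 15 4'-hydroxy-5-methoxy-7-(methoxymethoxy)-5'-prenyl-3'-(triisopropylsilyloxy)isoflavone
Conditions: TIPSCl (1.05 equiv), imidazole (2 equiv), DMF, 0 °C
Reagents that add atoms: triisopropylsilyl chloride (TIPSCl), CC(C)[Si](Cl)(C(C)C)C(C)C
Why: Silylation of a phenol with a bulky silyl chloride and imidazole, in which the 3'-hydroxyl has only a hydrogen on its free flank while the 4'-hydroxyl is wedged between O3' and the prenyl group, so both the rate and any silyl equilibration between the two oxygens should favour the 3'-silyl ether.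

Step 9
Reactants: 15 4'-hydroxy-5-methoxy-7-(methoxymethoxy)-5'-prenyl-3'-(triisopropylsilyloxy)isoflavone
Product: 16 4',5-dimethoxy-7-(methoxymethoxy)-5'-prenyl-3'-(triisopropylsilyloxy)isoflavone
Conditions: MeOH (3 equiv), PPh3 (1.5 equiv), DIAD (1.5 equiv), THF, 0 °C to rt
Reagents that add atoms: methanol, CO
Why: Mitsunobu O-alkylation of the remaining phenol with methanol, in which the methoxyphosphonium ion methylates the phenoxide within a tight ion pair and without free base, which should keep the silyl group on O3' where a carbonate-mediated alkylation could let it migrate.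

Step 10
Reactants: 16 4',5-dimethoxy-7-(methoxymethoxy)-5'-prenyl-3'-(triisopropylsilyloxy)isoflavone
Product: 17 3'-hydroxy-4',5-dimethoxy-7-(methoxymethoxy)-5'-prenylisoflavone
Conditions: TBAF (1.1 equiv), AcOH (1.1 equiv), THF, 0 °C
Reagents that add atoms: none
Why: Fluoride cleavage of the aryl silyl ether (desilylation), buffered with acetic acid so that the base-sensitive pyranone ring and the MOM ether are not touched.

Step 11
Reactants: 17 3'-hydroxy-4',5-dimethoxy-7-(methoxymethoxy)-5'-prenylisoflavone
Product: 18 3',7-dihydroxy-4',5-dimethoxy-5'-prenylisoflavone (target)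
Conditions: 3 M aq. HCl, MeOH, 45 °C
Reagents that add atoms: none
Why: Acid-catalysed transacetalization removes the 7-O-MOM group, and since O4' is now a methyl ether the prenyl group has no neighbouring hydroxyl with which to form a chroman, while the aryl methyl ethers are stable to protic acid.

**Compound list**

1 | 2',4',6'-trihydroxyacetophenone | CC(=O)c1c(O)cc(O)cc1O | starting material
2 | 2',6'-dihydroxy-4'-(methoxymethoxy)acetophenone | CC(=O)c1c(O)cc(OCOC)cc1O | intermediate
3 | 2'-hydroxy-6'-methoxy-4'-(methoxymethoxy)acetophenone | CC(=O)c1c(O)cc(OCOC)cc1OC | intermediate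
4 | N,N-dimethylformamide dimethyl acetal | COC(OC)N(C)C | starting material
5 | (E)-3-(dimethylamino)-1-[2-hydroxy-6-methoxy-4-(methoxymethoxy)phenyl]prop-2-en-1-one | CN(C)/C=C/C(=O)c1c(O)cc(OCOC)cc1OC | intermediate
6 | catechol | Oc1ccccc1O | starting material
7 | 1,2-bis(methoxymethoxy)benzene | COCOc1ccccc1OCOC | intermediate
8 | prenyl bromide (1-bromo-3-methylbut-2-ene) | CC(C)=CCBr | starting material
9 | 2,3-bis(methoxymethoxy)phenyllithium (not isolated) | [Li]c1cccc(OCOC)c1OCOC | intermediate
10 | 1,2-bis(methoxymethoxy)-3-(3-methylbut-2-en-1-yl)benzene | COCOc1cccc(CC=C(C)C)c1OCOC | intermediate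
11 | 3-prenylcatechol, 3-(3-methylbut-2-en-1-yl)benzene-1,2-diol | Oc1cccc(CC=C(C)C)c1O | intermediate
12 | 3-prenyl-ortho-benzoquinone, 3-(3-methylbut-2-en-1-yl)cyclohexa-3,5-diene-1,2-dione (not isolated) | O=C1C=CC=C(CC=C(C)C)C1=O | intermediate
13 | 2-(dimethylamino)-3-[3,4-dihydroxy-5-(3-methylbut-2-en-1-yl)phenyl]-5-methoxy-7-(methoxymethoxy)chroman-4-one (aminal, not isolated; transient mixture of racemic diastereomers, both centres lost on elimination) | COCOc1cc(OC)c2c(c1)OC(N(C)C)C(c1cc(O)c(O)c(CC=C(C)C)c1)C2=O | intermediate
14 | 3',4'-dihydroxy-5-methoxy-7-(methoxymethoxy)-5'-prenylisoflavone | COCOc1cc(OC)c2c(c1)occ(-c1cc(O)c(O)c(CC=C(C)C)c1)c2=O | intermediate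
15 | 4'-hydroxy-5-methoxy-7-(methoxymethoxy)-5'-prenyl-3'-(triisopropylsilyloxy)isoflavone | COCOc1cc(OC)c2c(c1)occ(-c1cc(O[Si](C(C)C)(C(C)C)C(C)C)c(O)c(CC=C(C)C)c1)c2=O | intermediate
16 | 4',5-dimethoxy-7-(methoxymethoxy)-5'-prenyl-3'-(triisopropylsilyloxy)isoflavone | COCOc1cc(OC)c2c(c1)occ(-c1cc(O[Si](C(C)C)(C(C)C)C(C)C)c(OC)c(CC=C(C)C)c1)c2=O | intermediate
17 | 3'-hydroxy-4',5-dimethoxy-7-(methoxymethoxy)-5'-prenylisoflavone | COCOc1cc(OC)c2c(c1)occ(-c1cc(O)c(OC)c(CC=C(C)C)c1)c2=O | intermediate
18 | 3',7-dihydroxy-4',5-dimethoxy-5'-prenylisoflavone | COc1c(O)cc(-c2coc3cc(O)cc(OC)c3c2=O)cc1CC=C(C)C | target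

**Step count**

Total steps: 11 (steps 1–3 for ring A, steps 4–6 for ring B, step 7 for the union, steps 8–11 for the end game).
Longest linear sequence: 8 steps (1, 2, 3, 7, 8, 9, 10, 11; the branch 4, 5, 6, 7–11 is equally long).

**Steps most likely to fail**

1. Step 7 (anodic coupling and ring closure).
   - What may go wrong: the electrogenerated quinone may be consumed before the enaminone attacks it through carbon, by isomerization to a quinone methide through its benzylic and allylic CH2 group, by self-coupling, or by addition of water. The enaminone may also cyclize to the C3-unsubstituted chromone before it is arylated, and the product catechol may be oxidized further.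
   - Fallback with known chemistry, setting out from 5 and 11 and returning at 14: enaminone 5 is cyclized with I2 in MeOH at rt to 3-iodo-5-methoxy-7-(methoxymethoxy)-4H-chromen-4-one F1. Catechol 11 is silylated on both oxygens (TBSCl, imidazole, DMF) to 1,2-bis(tert-butyldimethylsilyloxy)-3-(3-methylbut-2-en-1-yl)benzene F2. F2 is borylated with B2pin2, [Ir(OMe)(cod)]2 and 4,4'-di-tert-butyl-2,2'-bipyridine at C5, its only C–H without an ortho substituent, to give 2-[3,4-bis(tert-butyldimethylsilyloxy)-5-(3-methylbut-2-en-1-yl)phenyl]-4,4,5,5-tetramethyl-1,3,2-dioxaborolane F3. Suzuki–Miyaura coupling of F1 with F3 (Pd(dppf)Cl2, K3PO4, dioxane–water, 70 °C) should give 3',4'-bis(tert-butyldimethylsilyloxy)-5-methoxy-7-(methoxymethoxy)-5'-prenylisoflavone F4, and TBAF with AcOH in THF then releases catechol 14.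

2. Step 9 (methylation of O4').
   - What may go wrong: migration of the silyl group from O3' to O4' at the phenoxide stage would scramble the position of the methyl group, and alkylation of the doubly flanked phenol may be slow.
   - Fallback, setting out from 14 and returning at 18: the silyl group is replaced by an acetal that cannot migrate. Catechol 14 is treated with MOMCl (1.0 equiv) and DIPEA in CH2Cl2 at −20 °C, which should alkylate the less hindered O3' to give 4'-hydroxy-5-methoxy-3',7-bis(methoxymethoxy)-5'-prenylisoflavone F5; any regioisomer is removed at this stage. Ordinary methylation (MeI, K2CO3, acetone) gives 4',5-dimethoxy-3',7-bis(methoxymethoxy)-5'-prenylisoflavone F6, and 3 M HCl in MeOH at 45 °C removes both acetals in one operation to give 18, which also saves one step.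

3. Step 6 (release of the prenylcatechol).
   - What may go wrong: acid-induced cyclization of the freed ortho-prenyl phenol onto the protonated olefin (chroman formation) may compete with acetal cleavage.
   - Fallback, setting out from 6 and 8 and returning at 11: the protecting groups are avoided altogether. The monosodium salt of catechol 6 (NaH, 1 equiv, toluene) is alkylated with prenyl bromide 8 at rt; in the non-polar, non-dissociating medium the phenoxide reacts through its ortho carbon, and 11 is separated from O-prenyl ether and dialkylated material by chromatography. This fallback makes no new compound (F0).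

**Further compounds**

F1 | step 7 | 3-iodo-5-methoxy-7-(methoxymethoxy)-4H-chromen-4-one | COCOc1cc(OC)c2c(c1)occ(I)c2=O
F2 | step 7 | 1,2-bis(tert-butyldimethylsilyloxy)-3-(3-methylbut-2-en-1-yl)benzene | CC(C)=CCc1cccc(O[Si](C)(C)C(C)(C)C)c1O[Si](C)(C)C(C)(C)C
F3 | step 7 | 2-[3,4-bis(tert-butyldimethylsilyloxy)-5-(3-methylbut-2-en-1-yl)phenyl]-4,4,5,5-tetramethyl-1,3,2-dioxaborolane | CC(C)=CCc1cc(B2OC(C)(C)C(C)(C)O2)cc(O[Si](C)(C)C(C)(C)C)c1O[Si](C)(C)C(C)(C)C
F4 | step 7 | 3',4'-bis(tert-butyldimethylsilyloxy)-5-methoxy-7-(methoxymethoxy)-5'-prenylisoflavone | COCOc1cc(OC)c2c(c1)occ(-c1cc(O[Si](C)(C)C(C)(C)C)c(O[Si](C)(C)C(C)(C)C)c(CC=C(C)C)c1)c2=O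
F5 | step 9 | 4'-hydroxy-5-methoxy-3',7-bis(methoxymethoxy)-5'-prenylisoflavone | COCOc1cc(OC)c2c(c1)occ(-c1cc(OCOC)c(O)c(CC=C(C)C)c1)c2=O
F6 | step 9 | 4',5-dimethoxy-3',7-bis(methoxymethoxy)-5'-prenylisoflavone | COCOc1cc(OC)c2c(c1)occ(-c1cc(OCOC)c(OC)c(CC=C(C)C)c1)c2=O
F0 | step 6 | none | none
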